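**Strategy.** The carbocycle is a para-substituted six-membered ring: C1' bears the oxane C2, C4' the methyl group, and the vicinal C3'–Br/C4'–Cl pair is a masked C3'=C4' alkene. It is therefore cut into isoprene (C2'–C5' and the methyl) and a two-carbon ethynyl handle (C1', C6') on the quaternary C2 of a finished bromo-oxane. A cobalt-catalysed [4+2] cycloaddition closes this ring in one operation with para regiocontrol; the resulting cyclohexa-1,4-diene has two differentiated alkenes, C1'=C6' for hydroxyl-directed hydrogenation and C3'=C4' for catalyst-controlled epoxidation and stereospecific conversion into the trans-diequatorial bromochloride. The precursor is an alkynyl oxanol that contains no carbocycle.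

Key step: step 7

Remark: oxane locants are O1, C2 (quaternary, CH3), C3 (OAc), C5 (Br), C6 (CMe2); cyclohexyl locants are C1' (on C2), C3' (Br), C4' (Cl, CH3); L-(+)-diethyl tartrate means the (2R,3R)-ester.

Step 1
Reactants: 1 prop-2-yn-1-ol; 2 1-bromo-3-methylbut-2-ene (prenyl bromide)
Product: 4 (2Z)-2,6-dimethylhepta-2,5-dien-1-ol, via chelated alkenylmagnesium alkoxide 3 (not isolated)
Conditions: MeMgBr (3 equiv), CuI (10 mol%), THF/Et2O, −10 °C to rt; then 2, 0 °C to rt; aq. NH4Cl
Reagents that add atoms: methylmagnesium bromide (C[Mg]Br)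
Why: Copper-catalysed anti-carbomagnesiation of the propargylic alkoxide puts CH3 on C2 and magnesium on C3 cis to the CH2O group (five-membered chelate), and copper-mediated SN2 allylation of this alkenylmagnesium with retention fixes the 2Z geometry.

Step 2
Reactants: 4 (2Z)-2,6-dimethylhepta-2,5-dien-1-ol
Product: 5 [(2S,3R)-2-methyl-3-(3-methylbut-2-en-1-yl)oxiran-2-yl]methanol
Conditions: Ti(OiPr)4 (10 mol%), L-(+)-diethyl tartrate (12 mol%), t-BuOOH, 4 Å molecular sieves, CH2Cl2, −20 °C
Reagents that add atoms: tert-butyl hydroperoxide (CC(C)(C)OO)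
Why: Sharpless asymmetric epoxidation touches only the allylic-alcohol alkene, and the (2R,3R)-tartrate delivers oxygen to the face that gives the (2S) epoxy alcohol, so C2 (S) and C3 (R) are set by the catalyst.

Step 3
Reactants: 5 [(2S,3R)-2-methyl-3-(3-methylbut-2-en-1-yl)oxiran-2-yl]methanol
Product: 6 (2S,3S)-1,2-dihydroxy-2,6-dimethylhept-5-en-3-yl benzoate
Conditions: Ti(OiPr)4 (1.5 equiv), PhCO2H, CH2Cl2, rt
Reagents that add atoms: benzoic acid (OC(=O)c1ccccc1)
Why: Titanium-alkoxide-directed opening of the 2,3-epoxy alcohol, in which benzoate attacks the titanium-bound epoxide at C3 by SN2 with inversion and leaves the tertiary C2–O bond intact, giving (2S,3S).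

Step 4
Reactants: 6 (2S,3S)-1,2-dihydroxy-2,6-dimethylhept-5-en-3-yl benzoate
Product: 7 (2S,3S,5S)-5-bromo-2-(hydroxymethyl)-2,6,6-trimethyloxan-3-yl benzoate
Conditions: TBCO (2,4,4,6-tetrabromocyclohexa-2,5-dien-1-one, 1.1 equiv), MeNO2, 0 °C to rt, dark
Reagents that add atoms: 2,4,4,6-tetrabromocyclohexa-2,5-dien-1-one (O=C1C(Br)=CC(Br)(Br)C=C1Br)
Why: Bromoetherification in which the tertiary hydroxyl opens the bromonium ion at the dimethyl-substituted carbon (Markovnikov, 6-endo) through a chair with Br equatorial and the C3 benzoate axial (gauche to the ring oxygen, anti to the axial 2-methyl), so C5 is relayed from C2/C3 with Br trans to the benzoate.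

Step 5
Reactants: 7 (2S,3S,5S)-5-bromo-2-(hydroxymethyl)-2,6,6-trimethyloxan-3-yl benzoate
Product: 8 (2R,3S,5S)-5-bromo-2-formyl-2,6,6-trimethyloxan-3-yl benzoate
Conditions: TEMPO (10 mol%), PhI(OAc)2 (1.2 equiv), CH2Cl2, rt
Reagents that add atoms: none
Why: Oxoammonium (TEMPO) oxidation of the only free, primary hydroxyl stops at the aldehyde, and the quaternary C2 rules out epimerisation or β-elimination.

Step 6
Reactants: 8 (2R,3S,5S)-5-bromo-2-formyl-2,6,6-trimethyloxan-3-yl benzoate
Product: 10 (2S,3S,5S)-5-bromo-2-ethynyl-2,6,6-trimethyloxan-3-ol, via alkynyl benzoate 9 (not isolated)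
Conditions: dimethyl (1-diazo-2-oxopropyl)phosphonate, K2CO3, MeOH, 0 °C to rt; then prolonged stirring at rt
Reagents that add atoms: dimethyl (1-diazo-2-oxopropyl)phosphonate (CC(=O)C(=[N+]=[N-])P(=O)(OC)OC)
Why: Seyferth–Gilbert homologation with the Ohira–Bestmann reagent turns the non-enolisable aldehyde into the terminal alkyne (alkylidene carbene 1,2-shift), after which the same methoxide transesterifies the hindered benzoate and frees the C3 hydroxyl needed as a directing group.

Step 7
Reactants: 10 (2S,3S,5S)-5-bromo-2-ethynyl-2,6,6-trimethyloxan-3-ol; 11 isoprene (2-methylbuta-1,3-diene)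
Product: 12 (2S,3S,5S)-5-bromo-2,6,6-trimethyl-2-(4-methylcyclohexa-1,4-dien-1-yl)oxan-3-ol
Conditions: 11 (5 equiv), CoBr2(dppe) (10 mol%; dppe = 1,2-bis(diphenylphosphino)ethane), Zn powder (20 mol%), ZnI2 (20 mol%), CH2Cl2, rt
Reagents that add atoms: none
Why: This is a cobalt-catalysed neutral [4+2] cycloaddition: the low-valent cobalt–diphosphine cation generated from CoBr2(dppe), Zn and ZnI2 binds isoprene and the alkyne, couples them oxidatively to a cobaltacycle and releases the cyclohexa-1,4-diene by reductive elimination. The closest known reaction type is exactly this cobalt–diphosphine Diels–Alder reaction of unactivated terminal alkynes with 2-substituted butadienes, applied here to a hindered tertiary propargylic ether. The carbocycle is closed as an intermolecular [4+2] annulation that forms C1'–C2' and C6'–C5' in one operation and creates no stereocentre. The selectivity needed is regiochemical: the oxanyl group on the alkyne and the methyl of isoprene must end 1,4 (para), which is the normal outcome with diphosphine ligands and is reinforced by the bulk of the quaternary C2. The skipped diene product does not react further, and the free C3–OH, the ring ether and the neopentyl-type secondary bromide should be spectators under these mild, non-basic conditions.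

Step 8
Reactants: 12 (2S,3S,5S)-5-bromo-2,6,6-trimethyl-2-(4-methylcyclohexa-1,4-dien-1-yl)oxan-3-ol
Product: 13 (2S,3S,5S)-5-bromo-2,6,6-trimethyl-2-[(1R)-4-methylcyclohex-3-en-1-yl]oxan-3-ol
Conditions: [Rh(nbd)(dppb)]BF4 (5 mol%; nbd = norbornadiene, dppb = 1,4-bis(diphenylphosphino)butane), H2 (40 bar), CH2Cl2, rt
Reagents that add atoms: none
Why: Hydroxyl-directed homogeneous hydrogenation, in which the cationic rhodium catalyst is anchored by the axial C3–OH and adds H2 to the homoallylic C1'=C6' alkene from the face syn to it in the A(1,3)-minimised chelate (C6'–H eclipsing the C2–O1 bond), which should give (1'R) while the undirected C3'=C4' alkene is left alone.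

Step 9
Reactants: 13 (2S,3S,5S)-5-bromo-2,6,6-trimethyl-2-[(1R)-4-methylcyclohex-3-en-1-yl]oxan-3-ol
Product: 14 (2S,3S,5S)-5-bromo-2,6,6-trimethyl-2-[(1R)-4-methylcyclohex-3-en-1-yl]oxan-3-yl acetate
Conditions: Ac2O, DMAP (cat.), pyridine, CH2Cl2, rt
Reagents that add atoms: acetic anhydride (CC(=O)OC(C)=O)
Why: DMAP-catalysed acylation of the single hydroxyl installs the acetate of the target and protects C3–O from the later halogenation reagents.

Step 10
Reactants: 14 (2S,3S,5S)-5-bromo-2,6,6-trimethyl-2-[(1R)-4-methylcyclohex-3-en-1-yl]oxan-3-yl acetate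
Product: 15 (2S,3S,5S)-5-bromo-2,6,6-trimethyl-2-[(1S,3R,6R)-6-methyl-7-oxabicyclo[4.1.0]heptan-3-yl]oxan-3-yl acetate
Conditions: L-fructose-derived ketone catalyst of the Shi epoxidation (30 mol%), Oxone (2KHSO5·KHSO4·K2SO4), K2CO3, Bu4NHSO4, MeCN/CH2(OMe)2/aq. Na2B4O7 buffer, 0 °C
Reagents that add atoms: potassium peroxymonosulfate from Oxone ([K+].[O-]S(=O)(=O)OO)
Why: Shi epoxidation of the only alkene, where the chiral dioxirane (spiro transition state) rather than the remote C1' centre selects the face, the ketone enantiomer being chosen so that oxygen is delivered anti to the C1' substituent.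

Step 11
Reactants: 15 (2S,3S,5S)-5-bromo-2,6,6-trimethyl-2-[(1S,3R,6R)-6-methyl-7-oxabicyclo[4.1.0]heptan-3-yl]oxan-3-yl acetate
Product: 16 (2S,3S,5S)-5-bromo-2-[(1R,3S,4S)-4-bromo-3-hydroxy-4-methylcyclohexyl]-2,6,6-trimethyloxan-3-yl acetate
Conditions: HBr (48% aq.), THF, −10 °C
Reagents that add atoms: hydrogen bromide (Br)
Why: Acid-mediated epoxide opening in which Markovnikov preference and trans-diaxial (Fürst–Plattner) opening coincide, so bromide attacks the tertiary C4' axially with inversion and gives the trans-diaxial bromohydrin.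

Step 12
Reactants: 16 (2S,3S,5S)-5-bromo-2-[(1R,3S,4S)-4-bromo-3-hydroxy-4-methylcyclohexyl]-2,6,6-trimethyloxan-3-yl acetate
Product: 17 acetylcaespitol, (2S,3S,5S)-5-bromo-2-[(1R,3R,4R)-3-bromo-4-chloro-4-methylcyclohexyl]-2,6,6-trimethyloxan-3-yl acetate
Conditions: Ph3P, N-chlorosuccinimide, CH2Cl2, 0 °C to rt
Reagents that add atoms: N-chlorosuccinimide (O=C1CCC(=O)N1Cl)
Why: Appel-type deoxychlorination with neighbouring-group participation, in which the antiperiplanar C4'–Br displaces the oxyphosphonium at C3' with inversion to a bromonium ion on the face syn to the C1' substituent and chloride opens it at the tertiary C4' (Markovnikov, inversion), leaving Br equatorial at C3' and Cl equatorial at C4'.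

**Compound list**

1 | prop-2-yn-1-ol | C#CCO | starting material
2 | 1-bromo-3-methylbut-2-ene | CC(C)=CCBr | starting material
3 | (Z)-[3-(bromomagnesiooxy)-2-methylprop-1-en-1-yl]magnesium bromide | Br[Mg]OC/C(C)=C\[Mg]Br | intermediate (not isolated)
4 | (2Z)-2,6-dimethylhepta-2,5-dien-1-ol | OC/C(C)=C\CC=C(C)C | intermediate
5 | [(2S,3R)-2-methyl-3-(3-methylbut-2-en-1-yl)oxiran-2-yl]methanol | OC[C@]1(C)O[C@@H]1CC=C(C)C | intermediate
6 | (2S,3S)-1,2-dihydroxy-2,6-dimethylhept-5-en-3-yl benzoate | O=C(c1ccccc1)O[C@@H](CC=C(C)C)[C@](O)(C)CO | intermediate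
7 | (2S,3S,5S)-5-bromo-2-(hydroxymethyl)-2,6,6-trimethyloxan-3-yl benzoate | O=C(c1ccccc1)O[C@H]1C[C@H](Br)C(C)(C)O[C@@]1(C)CO | intermediate
8 | (2R,3S,5S)-5-bromo-2-formyl-2,6,6-trimethyloxan-3-yl benzoate | O=C(c1ccccc1)O[C@H]1C[C@H](Br)C(C)(C)O[C@@]1(C)C=O | intermediate
9 | (2S,3S,5S)-5-bromo-2-ethynyl-2,6,6-trimethyloxan-3-yl benzoate | O=C(c1ccccc1)O[C@H]1C[C@H](Br)C(C)(C)O[C@@]1(C)C#C | intermediate (not isolated)
10 | (2S,3S,5S)-5-bromo-2-ethynyl-2,6,6-trimethyloxan-3-ol | O[C@H]1C[C@H](Br)C(C)(C)O[C@@]1(C)C#C | intermediate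
11 | isoprene (2-methylbuta-1,3-diene) | C=CC(C)=C | starting material
12 | (2S,3S,5S)-5-bromo-2,6,6-trimethyl-2-(4-methylcyclohexa-1,4-dien-1-yl)oxan-3-ol | O[C@H]1C[C@H](Br)C(C)(C)O[C@@]1(C)C1=CCC(C)=CC1 | intermediate
13 | (2S,3S,5S)-5-bromo-2,6,6-trimethyl-2-[(1R)-4-methylcyclohex-3-en-1-yl]oxan-3-ol | O[C@H]1C[C@H](Br)C(C)(C)O[C@@]1(C)[C@@H]1CCC(C)=CC1 | intermediate
14 | (2S,3S,5S)-5-bromo-2,6,6-trimethyl-2-[(1R)-4-methylcyclohex-3-en-1-yl]oxan-3-yl acetate | CC(=O)O[C@H]1C[C@H](Br)C(C)(C)O[C@@]1(C)[C@@H]1CCC(C)=CC1 | intermediate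
15 | (2S,3S,5S)-5-bromo-2,6,6-trimethyl-2-[(1S,3R,6R)-6-methyl-7-oxabicyclo[4.1.0]heptan-3-yl]oxan-3-yl acetate | CC(=O)O[C@H]1C[C@H](Br)C(C)(C)O[C@@]1(C)[C@@H]1CC[C@@]2(C)O[C@H]2C1 | intermediate
16 | (2S,3S,5S)-5-bromo-2-[(1R,3S,4S)-4-bromo-3-hydroxy-4-methylcyclohexyl]-2,6,6-trimethyloxan-3-yl acetate | CC(=O)O[C@H]1C[C@H](Br)C(C)(C)O[C@@]1(C)[C@@H]1CC[C@](C)(Br)[C@@H](O)C1 | intermediate
17 | acetylcaespitol, (2S,3S,5S)-5-bromo-2-[(1R,3R,4R)-3-bromo-4-chloro-4-methylcyclohexyl]-2,6,6-trimethyloxan-3-yl acetate | CC(=O)O[C@H]1C[C@H](Br)C(C)(C)O[C@@]1(C)[C@@H]1CC[C@@](C)(Cl)[C@H](Br)C1 | target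

**Totals.** Total step count: 12. Longest linear sequence: 12 steps (from 1).

**Three steps most likely to fail**

1. Step 8 (directed hydrogenation). The two chelate rotamers may not be discriminated well enough, giving poor facial selectivity at C1', and the catalyst may also isomerise or reduce the C3'=C4' alkene. Fallback (C1' set last by the ring's own stereocentres instead of by the hydroxyl): diene 12 is acetylated (Ac2O, DMAP, pyridine) to (2S,3S,5S)-5-bromo-2,6,6-trimethyl-2-(4-methylcyclohexa-1,4-dien-1-yl)oxan-3-yl acetate F1. Shi epoxidation with the L-fructose-derived ketone and Oxone, chemoselective for the less hindered C3'=C4' alkene, gives (2S,3S,5S)-5-bromo-2,6,6-trimethyl-2-[(1S,6R)-6-methyl-7-oxabicyclo[4.1.0]hept-3-en-3-yl]oxan-3-yl acetate F2. Aqueous HBr opens it at the tertiary carbon to (2S,3S,5S)-5-bromo-2-[(4S,5S)-4-bromo-5-hydroxy-4-methylcyclohex-1-en-1-yl]-2,6,6-trimethyloxan-3-yl acetate F3. Ph3P/N-chlorosuccinimide converts this through the bromonium ion (no chair-locking substituent, so opening is purely Markovnikov) into (2S,3S,5S)-5-bromo-2-[(4R,5R)-5-bromo-4-chloro-4-methylcyclohex-1-en-1-yl]-2,6,6-trimethyloxan-3-yl acetate F4. Hydrogen-atom-transfer hydrogenation (Mn(dpm)3, PhSiH3, t-BuOOH, i-PrOH) then reduces C1'=C6', the hydrogen atom reaching the tertiary C1' radical anti to the pseudo-axial C3'–Br, and the route is rejoined at 17.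

2. Step 4 (bromoetherification). 5-exo closure to an oxolane may compete, and the two chair transition states may be too close in energy, so that C5 is formed with poor diastereocontrol. Fallback (C5 set by a catalyst instead of by the chair): Shi epoxidation of 6 with the D-fructose-derived ketone and Oxone gives (2S,3S,5R)-5,6-epoxy-1,2-dihydroxy-2,6-dimethylheptan-3-yl benzoate F5. Li2NiBr4 in THF opens the epoxide at the secondary C5 with inversion to (2S,3S,5S)-5-bromo-1,2,6-trihydroxy-2,6-dimethylheptan-3-yl benzoate F6. Ionisation of the tertiary C6–OH in (CF3)2CHOH with catalytic TfOH, assisted by the neighbouring bromine (bromonium ion of fixed configuration), and capture by the C2 hydroxyl at C6 returns to the route at 7.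

3. Step 12 (bromonium opening). Chloride may open the bromonium ion at the secondary C3' in the trans-diaxial mode instead of at the tertiary C4', giving the halogen-transposed isomer. Fallback (thermodynamic isomerisation instead of kinetic regiocontrol): 16 is taken under the same activation, in a non-polar solvent, to the diaxial isomer (2S,3S,5S)-5-bromo-2-[(1R,3S,4S)-4-bromo-3-chloro-4-methylcyclohexyl]-2,6,6-trimethyloxan-3-yl acetate F7. Heating F7 (melt or decalin, about 150 °C) should trigger the thermal diaxial-to-diequatorial dyotropic 1,2-interchange of vicinal halogens, which moves Br to C3' and Cl to C4' with inversion at both carbons and returns to the route at 17. The position of this equilibrium is not certain; it may not favour 17.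

**Further compounds**

F1 | step 8 | (2S,3S,5S)-5-bromo-2,6,6-trimethyl-2-(4-methylcyclohexa-1,4-dien-1-yl)oxan-3-yl acetate | CC(=O)O[C@H]1C[C@H](Br)C(C)(C)O[C@@]1(C)C1=CCC(C)=CC1
F2 | step 8 | (2S,3S,5S)-5-bromo-2,6,6-trimethyl-2-[(1S,6R)-6-methyl-7-oxabicyclo[4.1.0]hept-3-en-3-yl]oxan-3-yl acetate | CC(=O)O[C@H]1C[C@H](Br)C(C)(C)O[C@@]1(C)C1=CC[C@@]2(C)O[C@H]2C1
F3 | step 8 | (2S,3S,5S)-5-bromo-2-[(4S,5S)-4-bromo-5-hydroxy-4-methylcyclohex-1-en-1-yl]-2,6,6-trimethyloxan-3-yl acetate | CC(=O)O[C@H]1C[C@H](Br)C(C)(C)O[C@@]1(C)C1=CC[C@](C)(Br)[C@@H](O)C1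
F4 | step 8 | (2S,3S,5S)-5-bromo-2-[(4R,5R)-5-bromo-4-chloro-4-methylcyclohex-1-en-1-yl]-2,6,6-trimethyloxan-3-yl acetate | CC(=O)O[C@H]1C[C@H](Br)C(C)(C)O[C@@]1(C)C1=CC[C@@](C)(Cl)[C@H](Br)C1
F5 | step 4 | (2S,3S,5R)-5,6-epoxy-1,2-dihydroxy-2,6-dimethylheptan-3-yl benzoate | O=C(c1ccccc1)O[C@@H](C[C@H]1OC1(C)C)[C@](O)(C)CO
F6 | step 4 | (2S,3S,5S)-5-bromo-1,2,6-trihydroxy-2,6-dimethylheptan-3-yl benzoate | O=C(c1ccccc1)O[C@@H](C[C@H](Br)C(C)(C)O)[C@](O)(C)CO
F7 | step 12 | (2S,3S,5S)-5-bromo-2-[(1R,3S,4S)-4-bromo-3-chloro-4-methylcyclohexyl]-2,6,6-trimethyloxan-3-yl acetate | CC(=O)O[C@H]1C[C@H](Br)C(C)(C)O[C@@]1(C)[C@@H]1CC[C@](C)(Br)[C@@H](Cl)C1
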